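**Retrosynthetic overview** (ring A = the diol ring, C1–C6 as in the name of the target; ring B = the bromohydrin ring, C1′ = CH carrying the linker, C2′ = CH2, C3′ = CHBr, C4′ = C(CH3)OH)
1. The C3–CH2 bond of ring A is cut first: alkylation of a ring A ketone enolate with a 2-(ring B)-allyl bromide. Ring A is bought as (S)-carvone, whose isopropenyl-bearing stereocentre relays the other three of ring A.
2. In ring B the C4′ methyl comes from MeTi(OCHMe2)3 addition to a ketone and the C3′ bromine from the α-position of that ketone. This leads back to an (S)-4-substituted cyclohex-2-enone whose C2=C3 double bond is the later C3′–C2′ bond.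
3. Enabling feature: with C4′ as a carbonyl carbon, C3′ is its α-carbon and C2′ its β-carbon, and C4′ and C2′ are 1,5-related through C5′–C6′–C1′. Ring B is therefore the aldol condensation product of a 2-substituted 5-oxohexanal, the Michael adduct of an aldehyde and methyl vinyl ketone.
4. One catalyst-set stereocentre (C1′) is made in the same operation that forms the C3′–C2′ bond and closes ring B; C3′ and C4′ are then relayed from it by substrate control.
5. Ring B is the only ring formed (step 1); ring A is carried in from carvone and joined in step 14.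

Key step: step 1

Remark on the chemistry: 4,4-dimethoxybutanal (mono-dimethyl acetal of succinaldehyde) is taken as a catalogue chemical; the (S)-configured pyrrolidine catalyst is assigned from the usual facial bias of diarylprolinol ether enamines, and its enantiomer would be used if the opposite sense were found.

**Ring B fragment**

Step 1
Reactants: 1 4,4-dimethoxybutanal; 2 but-3-en-2-one (methyl vinyl ketone)
Product: 5 (S)-4-(2,2-dimethoxyethyl)cyclohex-2-en-1-one, via keto-aldehyde 3 (not isolated), via aldol adduct 4 (not isolated)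
Conditions: (S)-2-[methoxy(diphenyl)methyl]pyrrolidine (5 mol %), ethyl 3,4-dihydroxybenzoate (20 mol %), neat, 4 °C; excess 2 removed in vacuo; then LiOH, propan-2-ol, rt
Reagents that add atoms: none
Why: The amine condenses with 1 to an E-enamine whose α-carbon adds to the β-carbon of 2 on the face remote from the methoxydiphenylmethyl group (Michael addition) to release keto-aldehyde 3; LiOH then forms the methyl-ketone enolate, whose terminal carbon attacks the formyl carbon to give 4, and E1cB loss of water gives 5. The closest known reaction type is the amine-catalysed asymmetric Michael addition of aldehydes to vinyl ketones followed by aldol condensation (Robinson-type annulation to 4-substituted cyclohex-2-enones). Ring B closes in the aldol event by a 6-(enolendo)-exo-trig attack that forms the C2–C3 bond of the enone, the later CHBr–CH2 bond. The one lasting stereocentre (C4 of 5, later C1′) is set by the catalyst through shielding of one enamine face, and the carbinol centre of 4 is lost on dehydration. Only the methyl terminus of the ketone can reach the aldehyde through a six-membered transition state (the other enolization modes would give four-membered rings), the acetal keeps the second formyl group out of the reaction, and C4 should hold its configuration because ring closure outruns enolization of the aldehyde and the centre is γ to the carbonyl after dehydration. The step thus builds ring B, sets the stereocentre from which C3′ and C4′ are relayed, and places the C=C so that the later enolate can form only towards C3′.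

Step 2
Reactants: 5 (S)-4-(2,2-dimethoxyethyl)cyclohex-2-en-1-one
Product: 7 (S)-2-bromo-4-(2,2-dimethoxyethyl)cyclohex-2-en-1-one, via dibromide 6 (not isolated)
Conditions: Br2, CH2Cl2, 0 °C; then Et3N, 0 °C → rt
Reagents that add atoms: bromine, BrBr
Why: Bromine adds across the enone C=C and Et3N removes HBr from the dibromide (addition–elimination α-bromination of an enone), which should place bromine only on the α-carbon and creates no stereocentre.

Step 3
Reactants: 7 (S)-2-bromo-4-(2,2-dimethoxyethyl)cyclohex-2-en-1-one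
Product: 9 (2R,4S)-2-bromo-4-(2,2-dimethoxyethyl)cyclohexan-1-one, via bromo-enolate 8 (not isolated)
Conditions: LiBH(CHMeEt)3, THF, −78 °C; then AcOH in THF, −78 °C; cold neutral work-up
Reagents that add atoms: none
Why: Conjugate hydride reduction of the enone by the trialkylborohydride gives the bromo-enolate regiospecifically, and kinetic C-protonation should occur axially through a chair-like transition state (stereoelectronic control), so that bromine ends equatorial and cis to the equatorial side chain at C4.

Step 4
Reactants: 9 (2R,4S)-2-bromo-4-(2,2-dimethoxyethyl)cyclohexan-1-one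
Product: 10 (1S,2R,4S)-2-bromo-4-(2,2-dimethoxyethyl)-1-methylcyclohexan-1-ol
Conditions: MeTi(OCHMe2)3 (from MeLi and ClTi(OCHMe2)3), Et2O, −40 → 0 °C; aq. NH4Cl
Reagents that add atoms: methyltitanium triisopropoxide, C[Ti](OC(C)C)(OC(C)C)OC(C)C (made in the flask from methyllithium, C[Li])
Why: Carbonyl addition of the non-basic organotitanium reagent should leave the α-bromo ketone unenolized, and equatorial attack, preferred by this reagent and reinforced because axial attack would drive the oxygen into eclipse with the equatorial C–Br bond, places CH3 equatorial and OH axial, cis to bromine.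

Step 5
Reactants: 10 (1S,2R,4S)-2-bromo-4-(2,2-dimethoxyethyl)-1-methylcyclohexan-1-ol
Product: 11 2-[(1S,3R,4S)-3-bromo-4-hydroxy-4-methylcyclohexyl]acetaldehyde
Conditions: aq. HCl (1 M), acetone, rt
Reagents that add atoms: water, O
Why: Acid-catalysed hydrolysis of the dimethyl acetal frees the aldehyde without touching a stereocentre, the tertiary alcohol being deactivated towards ionization by the neighbouring C–Br bond.

Step 6
Reactants: 11 2-[(1S,3R,4S)-3-bromo-4-hydroxy-4-methylcyclohexyl]acetaldehyde
Product: 12 2-[(1R,3R,4S)-3-bromo-4-hydroxy-4-methylcyclohexyl]prop-2-enal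
Conditions: aq. CH2O (37 %), pyrrolidine (10 mol %), propionic acid (10 mol %), propan-2-ol, 45 °C
Reagents that add atoms: formaldehyde, C=O
Why: Amine/acid-catalysed Mannich-type condensation with formaldehyde and loss of water (α-methylenation of an aldehyde) installs the 1,1-disubstituted alkene at the only enolizable carbon, and the ring stereocentres are not involved.

Step 7
Reactants: 12 2-[(1R,3R,4S)-3-bromo-4-hydroxy-4-methylcyclohexyl]prop-2-enal
Product: 13 2-[(1R,3R,4S)-3-bromo-4-hydroxy-4-methylcyclohexyl]prop-2-en-1-ol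
Conditions: NaBH4, CeCl3·7H2O, MeOH, 0 °C
Reagents that add atoms: none
Why: Luche reduction should deliver hydride 1,2 to the enal and leave the alkene and the secondary bromide untouched.

Step 8
Reactants: 13 2-[(1R,3R,4S)-3-bromo-4-hydroxy-4-methylcyclohexyl]prop-2-en-1-ol
Product: 14 (1S,2R,4R)-2-bromo-4-(3-bromoprop-1-en-2-yl)-1-methylcyclohexan-1-ol
Conditions: CBr4, PPh3, CH2Cl2, 0 °C
Reagents that add atoms: carbon tetrabromide, BrC(Br)(Br)Br
Why: In the Appel reaction only the unhindered primary allylic alcohol is activated as its alkoxyphosphonium salt and displaced by bromide (SN2), the tertiary alcohol being too hindered to react.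

Step 9
Reactants: 14 (1S,2R,4R)-2-bromo-4-(3-bromoprop-1-en-2-yl)-1-methylcyclohexan-1-ol
Product: 15 triethyl{[(1S,2R,4R)-2-bromo-4-(3-bromoprop-1-en-2-yl)-1-methylcyclohexyl]oxy}silane
Conditions: Et3SiOTf, 2,6-lutidine, CH2Cl2, −78 → 0 °C
Reagents that add atoms: triethylsilyl trifluoromethanesulfonate, CC[Si](CC)(CC)OS(=O)(=O)C(F)(F)F
Why: O-Silylation of the tertiary alcohol with the silyl triflate and a hindered base masks the cis-bromohydrin, whose alkoxide would otherwise be prone to ring contraction under the basic coupling conditions.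

**Ring A fragment**

Step 10
Reactants: 16 (S)-(+)-carvone
Product: 17 (1S,4S,6S)-1-methyl-4-(prop-1-en-2-yl)-7-oxabicyclo[4.1.0]heptan-2-one
Conditions: H2O2 (30 % aq.), NaOH (cat.), MeOH, 0 °C
Reagents that add atoms: hydrogen peroxide, OO
Why: In this nucleophilic (Weitz–Scheffer) epoxidation hydroperoxide adds axially to the β-carbon anti to the isopropenyl group and the enolate closes on oxygen, so the epoxide should form trans to the isopropenyl group while the isolated alkene is untouched.

Step 11
Reactants: 17 (1S,4S,6S)-1-methyl-4-(prop-1-en-2-yl)-7-oxabicyclo[4.1.0]heptan-2-one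
Product: 19 (1S,4S)-1-methyl-4-(prop-1-en-2-yl)cyclohexane-1,2-diol (both C2 epimers), via epoxy alkoxide 18 (not isolated)
Conditions: LiAlH4, THF, 0 °C → reflux; aq. NaOH work-up
Reagents that add atoms: none
Why: Hydride reduces the ketone and then opens the epoxide by SN2 attack at the secondary carbon, so the tertiary C–O bond and its configuration are kept; the C2 configuration does not matter because this centre is oxidized in step 12.

Step 12
Reactants: 19 (1S,4S)-1-methyl-4-(prop-1-en-2-yl)cyclohexane-1,2-diol
Product: 20 (2S,5S)-2-hydroxy-2-methyl-5-(prop-1-en-2-yl)cyclohexan-1-one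
Conditions: (COCl)2, DMSO, CH2Cl2, −78 °C; then Et3N, −78 → 0 °C
Reagents that add atoms: none
Why: Swern oxidation converts the secondary alcohol into the ketone without cleaving the diol, and both C2 epimers should converge on one α-hydroxy ketone.

Step 13
Reactants: 20 (2S,5S)-2-hydroxy-2-methyl-5-(prop-1-en-2-yl)cyclohexan-1-one
Product: 21 (2S,5S)-2-methyl-5-(prop-1-en-2-yl)-2-[(triethylsilyl)oxy]cyclohexan-1-one
Conditions: Et3SiOTf, 2,6-lutidine, CH2Cl2, −78 → 0 °C
Reagents that add atoms: triethylsilyl trifluoromethanesulfonate, CC[Si](CC)(CC)OS(=O)(=O)C(F)(F)F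
Why: O-Silylation of the tertiary alcohol leaves a ketone that can be deprotonated at only one α-carbon.

**Union and completion**

Step 14
Reactants: 21 (2S,5S)-2-methyl-5-(prop-1-en-2-yl)-2-[(triethylsilyl)oxy]cyclohexan-1-one; 15 triethyl{[(1S,2R,4R)-2-bromo-4-(3-bromoprop-1-en-2-yl)-1-methylcyclohexyl]oxy}silane
Product: 23 (2S,5S,6R)-6-{2-[(1R,3R,4S)-3-bromo-4-methyl-4-[(triethylsilyl)oxy]cyclohexyl]prop-2-en-1-yl}-2-methyl-5-(prop-1-en-2-yl)-2-[(triethylsilyl)oxy]cyclohexan-1-one, via lithium enolate 22 (not isolated)
Conditions: LiN(CHMe2)2, THF, −78 °C; then 15, DMPU, −78 → −20 °C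
Reagents that add atoms: none
Why: Deprotonation can occur only at C6 (C2 is quaternary), and SN2 alkylation of the lithium enolate by the allylic bromide should take place anti to the neighbouring isopropenyl group to give the 5,6-trans product, which is also the thermodynamic epimer at this enolizable centre, while the hindered secondary bromide of 15 stays inert.

Step 15
Reactants: 23 (2S,5S,6R)-6-{2-[(1R,3R,4S)-3-bromo-4-methyl-4-[(triethylsilyl)oxy]cyclohexyl]prop-2-en-1-yl}-2-methyl-5-(prop-1-en-2-yl)-2-[(triethylsilyl)oxy]cyclohexan-1-one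
Product: 24 (1S,2S,5S,6R)-6-{2-[(1R,3R,4S)-3-bromo-4-methyl-4-[(triethylsilyl)oxy]cyclohexyl]prop-2-en-1-yl}-2-methyl-5-(prop-1-en-2-yl)-2-[(triethylsilyl)oxy]cyclohexan-1-ol
Conditions: NaBH4, MeOH–THF, 0 °C → rt
Reagents that add atoms: none
Why: In this carbonyl reduction hydride should enter axially because the equatorial trajectory is blocked by the axial C2 methyl group, which gives the equatorial alcohol trans to both neighbouring substituents.

Step 16
Reactants: 24 (1S,2S,5S,6R)-6-{2-[(1R,3R,4S)-3-bromo-4-methyl-4-[(triethylsilyl)oxy]cyclohexyl]prop-2-en-1-yl}-2-methyl-5-(prop-1-en-2-yl)-2-[(triethylsilyl)oxy]cyclohexan-1-ol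
Product: 25 (1S,2S,3R,4S)-3-{2-[(1R,3R,4S)-3-bromo-4-hydroxy-4-methylcyclohexyl]prop-2-en-1-yl}-1-methyl-4-(prop-1-en-2-yl)cyclohexane-1,2-diol (CNP0422107.2)
Conditions: HF·pyridine, pyridine, THF, 0 °C → rt
Reagents that add atoms: none
Why: Fluoride-driven cleavage of both tertiary triethylsilyl ethers under buffered, non-basic conditions should free the triol without ring contraction of the cis-bromohydrin or migration of the 1,1-disubstituted alkenes.

**Compound list**
1 | 4,4-dimethoxybutanal | COC(OC)CCC=O | starting material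
2 | but-3-en-2-one (methyl vinyl ketone) | CC(=O)C=C | starting material
3 | (S)-2-(2,2-dimethoxyethyl)-5-oxohexanal | COC(OC)C[C@@H](C=O)CCC(C)=O | intermediate
4 | (4S)-4-(2,2-dimethoxyethyl)-3-hydroxycyclohexan-1-one (carbinol centre unassigned) | COC(OC)C[C@@H]1CCC(=O)CC1O | intermediate
5 | (S)-4-(2,2-dimethoxyethyl)cyclohex-2-en-1-one | COC(OC)C[C@@H]1CCC(=O)C=C1 | intermediate
6 | (4S)-2,3-dibromo-4-(2,2-dimethoxyethyl)cyclohexan-1-one (trans-dibromide, C2 and C3 unassigned) | COC(OC)C[C@@H]1CCC(=O)C(Br)C1Br | intermediate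
7 | (S)-2-bromo-4-(2,2-dimethoxyethyl)cyclohex-2-en-1-one | COC(OC)C[C@@H]1CCC(=O)C(Br)=C1 | intermediate
8 | lithium (S)-2-bromo-4-(2,2-dimethoxyethyl)cyclohex-1-en-1-olate | COC(OC)C[C@@H]1CCC([O-])=C(Br)C1.[Li+] | intermediate
9 | (2R,4S)-2-bromo-4-(2,2-dimethoxyethyl)cyclohexan-1-one (Br and side chain cis) | COC(OC)C[C@@H]1CCC(=O)[C@H](Br)C1 | intermediate
10 | (1S,2R,4S)-2-bromo-4-(2,2-dimethoxyethyl)-1-methylcyclohexan-1-ol | COC(OC)C[C@@H]1CC[C@](C)(O)[C@H](Br)C1 | intermediate
11 | 2-[(1S,3R,4S)-3-bromo-4-hydroxy-4-methylcyclohexyl]acetaldehyde | O=CC[C@@H]1CC[C@](C)(O)[C@H](Br)C1 | intermediate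
12 | 2-[(1R,3R,4S)-3-bromo-4-hydroxy-4-methylcyclohexyl]prop-2-enal | O=CC(=C)[C@@H]1CC[C@](C)(O)[C@H](Br)C1 | intermediate
13 | 2-[(1R,3R,4S)-3-bromo-4-hydroxy-4-methylcyclohexyl]prop-2-en-1-ol | OCC(=C)[C@@H]1CC[C@](C)(O)[C@H](Br)C1 | intermediate
14 | (1S,2R,4R)-2-bromo-4-(3-bromoprop-1-en-2-yl)-1-methylcyclohexan-1-ol | BrCC(=C)[C@@H]1CC[C@](C)(O)[C@H](Br)C1 | intermediate
15 | triethyl{[(1S,2R,4R)-2-bromo-4-(3-bromoprop-1-en-2-yl)-1-methylcyclohexyl]oxy}silane | BrCC(=C)[C@@H]1CC[C@](C)(O[Si](CC)(CC)CC)[C@H](Br)C1 | intermediate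
16 | (S)-(+)-carvone, (5S)-2-methyl-5-(prop-1-en-2-yl)cyclohex-2-en-1-one | CC1=CC[C@@H](CC1=O)C(C)=C | starting material
17 | (1S,4S,6S)-1-methyl-4-(prop-1-en-2-yl)-7-oxabicyclo[4.1.0]heptan-2-one (epoxide trans to isopropenyl) | C1[C@@H](C(=C)C)C[C@@H]2O[C@]2(C)C1=O | intermediate
18 | 1-methyl-4-(prop-1-en-2-yl)-7-oxabicyclo[4.1.0]heptan-2-ol, ring centres as in 17, carbinol unassigned (present as its aluminium alkoxide) | C1[C@@H](C(=C)C)C[C@@H]2O[C@]2(C)C1O | intermediate
19 | (1S,4S)-1-methyl-4-(prop-1-en-2-yl)cyclohexane-1,2-diol (both C2 epimers) | C1[C@@H](C(=C)C)CC[C@](C)(O)C1O | intermediate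
20 | (2S,5S)-2-hydroxy-2-methyl-5-(prop-1-en-2-yl)cyclohexan-1-one | C1[C@@H](C(=C)C)CC[C@](C)(O)C1=O | intermediate
21 | (2S,5S)-2-methyl-5-(prop-1-en-2-yl)-2-[(triethylsilyl)oxy]cyclohexan-1-one | C1[C@@H](C(=C)C)CC[C@](C)(O[Si](CC)(CC)CC)C1=O | intermediate
22 | lithium (3S,6S)-6-methyl-3-(prop-1-en-2-yl)-6-[(triethylsilyl)oxy]cyclohex-1-en-1-olate | [Li+].[O-]C1=C[C@@H](C(=C)C)CC[C@]1(C)O[Si](CC)(CC)CC | intermediate
23 | (2S,5S,6R)-6-{2-[(1R,3R,4S)-3-bromo-4-methyl-4-[(triethylsilyl)oxy]cyclohexyl]prop-2-en-1-yl}-2-methyl-5-(prop-1-en-2-yl)-2-[(triethylsilyl)oxy]cyclohexan-1-one | C=C(C[C@@H]1[C@@H](C(=C)C)CC[C@](C)(O[Si](CC)(CC)CC)C1=O)[C@@H]1CC[C@](C)(O[Si](CC)(CC)CC)[C@H](Br)C1 | intermediate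
24 | (1S,2S,5S,6R)-6-{2-[(1R,3R,4S)-3-bromo-4-methyl-4-[(triethylsilyl)oxy]cyclohexyl]prop-2-en-1-yl}-2-methyl-5-(prop-1-en-2-yl)-2-[(triethylsilyl)oxy]cyclohexan-1-ol | C=C(C[C@@H]1[C@@H](C(=C)C)CC[C@](C)(O[Si](CC)(CC)CC)[C@H]1O)[C@@H]1CC[C@](C)(O[Si](CC)(CC)CC)[C@H](Br)C1 | intermediate
25 | (1S,2S,3R,4S)-3-{2-[(1R,3R,4S)-3-bromo-4-hydroxy-4-methylcyclohexyl]prop-2-en-1-yl}-1-methyl-4-(prop-1-en-2-yl)cyclohexane-1,2-diol (CNP0422107.2) | C=C(C[C@@H]1[C@@H](C(=C)C)CC[C@](C)(O)[C@H]1O)[C@@H]1CC[C@](C)(O)[C@H](Br)C1 | target

**Step count**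
Total: 16 steps. Longest linear sequence: 12 steps (steps 1–9, then 14–16); the ring A branch (steps 10–13) runs in parallel.

**Steps most likely to fail**

Step 3. The borohydride may attack the carbonyl or displace bromide instead of adding in the conjugate sense, and the kinetically formed equatorial bromide may equilibrate through the enol during quench or work-up, which would erode the C3′ configuration. The fallback sets out from 5 and comes back at 9. Conjugate reduction of 5 with LiBH(CHMeEt)3 and trapping with Me3SiCl should give the trimethylsilyl enol ether F1, with the double bond fixed towards the former α-carbon. N-Bromosuccinimide in THF at −78 °C should brominate F1 at that carbon, mainly from the axial direction, to the trans-bromo ketone F2. Exchange with LiBr in N,N-dimethylformamide (SN2 at the α-carbon with inversion) should equilibrate F2 with its equatorial epimer 9, which is separated while recovered F2 is resubmitted. This replaces kinetic protonation by bromination of a regiodefined enol ether and thermodynamic epimerization.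

Step 11. Hydride attack at the secondary epoxide carbon runs against the trans-diaxial opening preference of the conformer with an equatorial isopropenyl group, so the opening may be slow or may go in part at the tertiary carbon and give the wrong regioisomer. The fallback sets out from 17 and comes back at 19. NaBH4 in MeOH should reduce only the ketone and give the epoxy alcohol 18, now isolated. Sodium phenylselenide (PhSeSePh, NaBH4, EtOH, reflux), a much stronger and softer nucleophile, should open the epoxide at the secondary carbon to the hydroxy selenide F3. Bu3SnH with azobisisobutyronitrile in toluene at reflux should then remove selenium by a radical chain and give 19.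

Step 14. Alkylation of the hindered enolate may be slow, so that proton transfer between product and enolate, migration of the triethylsilyl group from the tertiary oxygen to the enolate oxygen, or O-alkylation can compete. The fallback sets out from 21 and comes back at 23. Condensation of 21 with H2NNMe2 (cat. AcOH, EtOH, reflux) should give the N,N-dimethylhydrazone F4. Deprotonation with LiN(CHMe2)2 gives an aza-enolate that is more nucleophilic and has no oxygen to accept silicon; alkylation by 15, anti to the isopropenyl group, should give the alkylated hydrazone F5. Hydrolysis with Cu(OAc)2 in aqueous THF should return ketone 23.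

Further compounds
F1 | step 3 | {[(4R)-4-(2,2-dimethoxyethyl)cyclohex-1-en-1-yl]oxy}trimethylsilane | COC(OC)C[C@@H]1CCC(O[Si](C)(C)C)=CC1
F2 | step 3 | (2S,4S)-2-bromo-4-(2,2-dimethoxyethyl)cyclohexan-1-one (Br and side chain trans) | COC(OC)C[C@@H]1CCC(=O)[C@@H](Br)C1
F3 | step 11 | (1R,4R,6R)-1-methyl-6-(phenylselanyl)-4-(prop-1-en-2-yl)cyclohexane-1,2-diol (both C2 epimers) | C1[C@@H](C(=C)C)C[C@@H]([Se]c2ccccc2)[C@](C)(O)C1O
F4 | step 14 | 1,1-dimethyl-2-[(2S,5S)-2-methyl-5-(prop-1-en-2-yl)-2-[(triethylsilyl)oxy]cyclohexylidene]hydrazine | C1[C@@H](C(=C)C)CC[C@](C)(O[Si](CC)(CC)CC)C1=NN(C)C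
F5 | step 14 | 2-[(2S,5S,6R)-6-{2-[(1R,3R,4S)-3-bromo-4-methyl-4-[(triethylsilyl)oxy]cyclohexyl]prop-2-en-1-yl}-2-methyl-5-(prop-1-en-2-yl)-2-[(triethylsilyl)oxy]cyclohexylidene]-1,1-dimethylhydrazine | C=C(C[C@@H]1[C@@H](C(=C)C)CC[C@](C)(O[Si](CC)(CC)CC)C1=NN(C)C)[C@@H]1CC[C@](C)(O[Si](CC)(CC)CC)[C@H](Br)C1
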